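**Remarks on the chemistry (made before the route).** The target is read as (3S,4S): the two benzyl groups are trans on the lactone and the C3 hydroxyl is cis to the C4 benzyl group. Butenolide 5 is assumed to be purchasable; it is otherwise available from furfural and l-menthol. "Up/down" refers to the lactone ring drawn flat with the menthyloxy group down.

**Retrosynthetic overview**
1. Target 22 ⇐ 19 (reductive removal of the menthyl acetal at C5) ⇐ β-hydroxy ketone 16 (hydrogenolysis of ArC=O and OBn) ⇐ isoxazoline 14 (N–O cleavage).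
2. 14 ⇐ [3+2] cycloaddition of nitrile oxide 13 (from veratraldehyde) to butenolide 9: the benzylic C–C4 bond and the tertiary C3–O bond are made together, cis, on the face anti to the menthyloxy group.
3. Enabling feature: the C3 hydroxyl oxygen and the benzylic carbon on C4 are 1,3-related and cis on the butanolide ring (O–C3–C4–CH2Ar, a reduced aldol), which is the retron of a 2-isoxazoline cis-fused across C3–C4.
4. 9 ⇐ Negishi coupling of bromobutenolide 7 (from 5) with benzylzinc reagent 8 (from syringaldehyde).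
5. Ring order: lactone ring bought with 5; temporary isoxazoline ring closed in step 8 and opened in step 9; lactone opened and re-closed in step 11; both arenes bought.

Key step: step 8

**Route**

Step 1
Reactants: 1 syringaldehyde (4-hydroxy-3,5-dimethoxybenzaldehyde)
Product: 2 4-(benzyloxy)-3,5-dimethoxybenzaldehyde
Conditions: BnBr, K2CO3, DMF, 60 °C
Reagents that add atoms: benzyl bromide BrCc1ccccc1
Why: Williamson ether synthesis on the acidic phenol should protect it as an ether that survives organozinc, cycloaddition and Raney Ni conditions and falls off in the later hydrogenolysis.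

Step 2
Reactants: 2 4-(benzyloxy)-3,5-dimethoxybenzaldehyde
Product: 3 [4-(benzyloxy)-3,5-dimethoxyphenyl]methanol
Conditions: NaBH4, MeOH/THF, 0 °C
Reagents that add atoms: none
Why: Borohydride reduction of an aryl aldehyde to the benzylic alcohol is reliable and touches nothing else.

Step 3
Reactants: 3 [4-(benzyloxy)-3,5-dimethoxyphenyl]methanol
Product: 4 2-(benzyloxy)-5-(chloromethyl)-1,3-dimethoxybenzene
Conditions: SOCl2, cat. DMF, CH2Cl2, 0 °C to rt; used promptly
Reagents that add atoms: thionyl chloride O=S(Cl)Cl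
Why: Chlorodehydroxylation through the chlorosulfite should give the electron-rich benzylic chloride, the halide of choice for clean zinc insertion.

Step 4
Reactants: 5 (5R)-5-[(1R,2S,5R)-menthyloxy]furan-2(5H)-one
Product: 7 (5R)-3-bromo-5-[(1R,2S,5R)-menthyloxy]furan-2(5H)-one, via dibromide 6 (not isolated)
Conditions: Br2, CH2Cl2, 0 °C; then Et3N, 0 °C to rt
Reagents that add atoms: bromine BrBr
Why: Anti addition of Br2 to the enoate followed by loss of HBr (acidic C3–H, β-bromide at C4) should give the α-bromobutenolide with the acetal centre untouched (bromination–dehydrobromination).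

Step 5
Reactants: 4 2-(benzyloxy)-5-(chloromethyl)-1,3-dimethoxybenzene; 7 (5R)-3-bromo-5-[(1R,2S,5R)-menthyloxy]furan-2(5H)-one
Product: 9 (5R)-3-[4-(benzyloxy)-3,5-dimethoxybenzyl]-5-[(1R,2S,5R)-menthyloxy]furan-2(5H)-one, via benzylzinc chloride 8 (not isolated)
Conditions: 4, Zn dust, LiCl, THF, 25 °C; then 7, Pd(OAc)2 (2 mol%), SPhos (4 mol%), THF, 25–40 °C
Reagents that add atoms: none
Why: LiCl-assisted insertion of zinc into the benzylic C–Cl bond and Negishi coupling (oxidative addition of zerovalent palladium into the vinylic C–Br bond, transmetalation, reductive elimination) should give the 3-benzylbutenolide without touching the acetal or the enoate.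

Step 6
Reactants: 10 veratraldehyde (3,4-dimethoxybenzaldehyde)
Product: 11 (E)-3,4-dimethoxybenzaldehyde oxime
Conditions: NH2OH·HCl, NaOAc, EtOH/H2O, rt
Reagents that add atoms: hydroxylamine hydrochloride NO.Cl
Why: Condensation of an aryl aldehyde with hydroxylamine gives the (E)-aldoxime reliably.

Step 7
Reactants: 11 (E)-3,4-dimethoxybenzaldehyde oxime
Product: 12 (Z)-N-hydroxy-3,4-dimethoxybenzimidoyl chloride
Conditions: N-chlorosuccinimide, DMF, 25–35 °C
Reagents that add atoms: N-chlorosuccinimide O=C1CCC(=O)N1Cl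
Why: C-chlorination of the aldoxime gives the hydroximoyl chloride, a storable precursor from which the nitrile oxide can be released slowly.

Step 8
Reactants: 9 (5R)-3-[4-(benzyloxy)-3,5-dimethoxybenzyl]-5-[(1R,2S,5R)-menthyloxy]furan-2(5H)-one; 12 (Z)-N-hydroxy-3,4-dimethoxybenzimidoyl chloride
Product: 14 (3aR,4R,6aS)-6a-[4-(benzyloxy)-3,5-dimethoxybenzyl]-3-(3,4-dimethoxyphenyl)-4-[(1R,2S,5R)-menthyloxy]-3a,4-dihydrofuro[3,4-d]isoxazol-6(6aH)-one, via nitrile oxide 13 (not isolated)
Conditions: solid NaHCO3, EtOAc, 40 °C; 12 (3 equiv) added in portions over 24 h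
Reagents that add atoms: none
Why: NaHCO3 dehydrochlorinates 12 to nitrile oxide 13, which adds in a concerted, asynchronous [3+2] fashion across C3=C4 of 9, its carbon terminus bonding to C4 and its oxygen to C3. The closest known reaction type is the Huisgen nitrile oxide–alkene cycloaddition as practised on 5-alkoxyfuran-2(5H)-ones, used here as a masked aldol addition. The only ring closed is the 2-isoxazoline, formed by the 1,3-dipolar cycloaddition itself, suprafacial on the alkene and therefore cis-fused to the lactone. The two new stereocentres (C3a, the future C4, and C6a, the future C3) are controlled by the acetal stereocentre C5: the dipole should approach the face anti to the menthyloxy group, and the cis fusion then places the C3–O bond cis to the new C4–C bond and the C3 benzyl group trans to it, as the target requires. The step needs regioselectivity (the fully substituted C3 should steer the bulkier carbon terminus to the less substituted C4, as with other trisubstituted alkenes), facial selectivity (secured by the C5 acetal) and addition faster than dipole dimerization (secured by slow release of 13 in excess over a mild heterogeneous base that leaves C5 unepimerized).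

Step 9
Reactants: 14 (3aR,4R,6aS)-6a-[4-(benzyloxy)-3,5-dimethoxybenzyl]-3-(3,4-dimethoxyphenyl)-4-[(1R,2S,5R)-menthyloxy]-3a,4-dihydrofuro[3,4-d]isoxazol-6(6aH)-one
Product: 16 (3S,4R,5R)-3-[4-(benzyloxy)-3,5-dimethoxybenzyl]-4-(3,4-dimethoxybenzoyl)-3-hydroxy-5-[(1R,2S,5R)-menthyloxy]dihydrofuran-2(3H)-one, via ketimine 15 (not isolated)
Conditions: H2 (1 atm), Raney Ni, B(OH)3, MeOH/THF/H2O, 25 °C
Reagents that add atoms: water O
Why: Hydrogenolysis of the weak N–O bond gives the β-hydroxy ketimine, which the boric acid-buffered water hydrolyses to the β-hydroxy ketone before C=N reduction (isoxazoline-to-aldol unmasking); no bond to C3 or C4 is broken, and the aroyl group at C4 already lies trans to both larger neighbours, so epimerization has no driving force.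

Step 10
Reactants: 16 (3S,4R,5R)-3-[4-(benzyloxy)-3,5-dimethoxybenzyl]-4-(3,4-dimethoxybenzoyl)-3-hydroxy-5-[(1R,2S,5R)-menthyloxy]dihydrofuran-2(3H)-one
Product: 19 (3S,4R,5R)-4-(3,4-dimethoxybenzyl)-3-hydroxy-3-(4-hydroxy-3,5-dimethoxybenzyl)-5-[(1R,2S,5R)-menthyloxy]dihydrofuran-2(3H)-one, via phenol ketone 17 (not isolated), via benzylic carbinol 18 (not isolated)
Conditions: H2 (4 atm), Pd(OH)2/C, AcOH, 50 °C
Reagents that add atoms: none
Why: Catalytic hydrogenolysis should first cleave the O-benzyl ether, then hydrogenate the electron-rich aryl ketone to the benzylic carbinol and hydrogenolyse that C–O bond to the methylene group, while the non-benzylic tertiary alcohol, the acetal and the lactone are inert.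

Step 11
Reactants: 19 (3S,4R,5R)-4-(3,4-dimethoxybenzyl)-3-hydroxy-3-(4-hydroxy-3,5-dimethoxybenzyl)-5-[(1R,2S,5R)-menthyloxy]dihydrofuran-2(3H)-one
Product: 22 (3S,4S)-4-(3,4-dimethoxybenzyl)-3-hydroxy-3-(4-hydroxy-3,5-dimethoxybenzyl)dihydrofuran-2(3H)-one, via aldehyde carboxylate 20 (not isolated), via hydroxy carboxylate 21 (not isolated)
Conditions: NaBH4, KOH, EtOH/H2O, N2, 0 °C to rt; then 2 M HCl to pH 1, rt
Reagents that add atoms: potassium hydroxide [K+].[OH-] (its oxygen becomes one of the two equivalent carboxylate oxygens and may remain as the lactone carbonyl oxygen)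
Why: Saponification opens the lactone, the freed hemiacetal expels menthol to give the aldehyde, NaBH4 present from the start reduces it at once, and acidification re-closes the γ-lactone on the original carboxyl carbon (hydrolysis–reduction–lactonization of a pseudo-ester), so the acetal carbon becomes the ring CH2 and no bond to C3 or C4 is broken.

**Compound list**

1 | syringaldehyde (4-hydroxy-3,5-dimethoxybenzaldehyde) | COc1cc(C=O)cc(OC)c1O | starting material
2 | 4-(benzyloxy)-3,5-dimethoxybenzaldehyde | COc1cc(C=O)cc(OC)c1OCc1ccccc1 | intermediate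
3 | [4-(benzyloxy)-3,5-dimethoxyphenyl]methanol | COc1cc(CO)cc(OC)c1OCc1ccccc1 | intermediate
4 | 2-(benzyloxy)-5-(chloromethyl)-1,3-dimethoxybenzene | COc1cc(CCl)cc(OC)c1OCc1ccccc1 | intermediate
5 | (5R)-5-[(1R,2S,5R)-menthyloxy]furan-2(5H)-one | O=C1C=C[C@H](O[C@@H]2C[C@H](C)CC[C@H]2C(C)C)O1 | starting material
6 | (5R)-3,4-trans-dibromo-5-[(1R,2S,5R)-menthyloxy]dihydrofuran-2(3H)-one, drawn with the C4 bromine anti to the menthyloxy group (formed in the flask) | O=C1[C@H](Br)[C@@H](Br)[C@H](O[C@@H]2C[C@H](C)CC[C@H]2C(C)C)O1 | intermediate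
7 | (5R)-3-bromo-5-[(1R,2S,5R)-menthyloxy]furan-2(5H)-one | O=C1C(Br)=C[C@H](O[C@@H]2C[C@H](C)CC[C@H]2C(C)C)O1 | intermediate
8 | [4-(benzyloxy)-3,5-dimethoxybenzyl]zinc chloride (formed in the flask) | COc1cc(C[Zn]Cl)cc(OC)c1OCc1ccccc1 | intermediate
9 | (5R)-3-[4-(benzyloxy)-3,5-dimethoxybenzyl]-5-[(1R,2S,5R)-menthyloxy]furan-2(5H)-one | COc1cc(CC2=C[C@H](O[C@@H]3C[C@H](C)CC[C@H]3C(C)C)OC2=O)cc(OC)c1OCc1ccccc1 | intermediate
10 | veratraldehyde (3,4-dimethoxybenzaldehyde) | COc1ccc(C=O)cc1OC | starting material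
11 | (E)-3,4-dimethoxybenzaldehyde oxime | COc1ccc(/C=N/O)cc1OC | intermediate
12 | (Z)-N-hydroxy-3,4-dimethoxybenzimidoyl chloride | COc1ccc(/C(Cl)=N/O)cc1OC | intermediate
13 | 3,4-dimethoxybenzonitrile oxide (formed in the flask) | COc1ccc(C#[N+][O-])cc1OC | intermediate
14 | (3aR,4R,6aS)-6a-[4-(benzyloxy)-3,5-dimethoxybenzyl]-3-(3,4-dimethoxyphenyl)-4-[(1R,2S,5R)-menthyloxy]-3a,4-dihydrofuro[3,4-d]isoxazol-6(6aH)-one; cis ring fusion, isoxazoline C and O anti to the menthyloxy group | COc1ccc(cc1OC)C2=NO[C@]3(Cc4cc(OC)c(OCc5ccccc5)c(OC)c4)C(=O)O[C@@H](O[C@@H]6C[C@H](C)CC[C@H]6C(C)C)[C@H]23 | intermediate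
15 | (3S,4R,5R)-3-[4-(benzyloxy)-3,5-dimethoxybenzyl]-4-[(3,4-dimethoxyphenyl)(imino)methyl]-3-hydroxy-5-[(1R,2S,5R)-menthyloxy]dihydrofuran-2(3H)-one (formed in the flask) | COc1ccc(C(=N)[C@H]2[C@H](O[C@@H]3C[C@H](C)CC[C@H]3C(C)C)OC(=O)[C@]2(O)Cc2cc(OC)c(OCc3ccccc3)c(OC)c2)cc1OC | intermediate
16 | (3S,4R,5R)-3-[4-(benzyloxy)-3,5-dimethoxybenzyl]-4-(3,4-dimethoxybenzoyl)-3-hydroxy-5-[(1R,2S,5R)-menthyloxy]dihydrofuran-2(3H)-one | COc1ccc(C(=O)[C@H]2[C@H](O[C@@H]3C[C@H](C)CC[C@H]3C(C)C)OC(=O)[C@]2(O)Cc2cc(OC)c(OCc3ccccc3)c(OC)c2)cc1OC | intermediate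
17 | (3S,4R,5R)-4-(3,4-dimethoxybenzoyl)-3-hydroxy-3-(4-hydroxy-3,5-dimethoxybenzyl)-5-[(1R,2S,5R)-menthyloxy]dihydrofuran-2(3H)-one (formed in the flask) | COc1ccc(C(=O)[C@H]2[C@H](O[C@@H]3C[C@H](C)CC[C@H]3C(C)C)OC(=O)[C@]2(O)Cc2cc(OC)c(O)c(OC)c2)cc1OC | intermediate
18 | (3S,4R,5R)-4-[(3,4-dimethoxyphenyl)(hydroxy)methyl]-3-hydroxy-3-(4-hydroxy-3,5-dimethoxybenzyl)-5-[(1R,2S,5R)-menthyloxy]dihydrofuran-2(3H)-one, either carbinol epimer (formed in the flask) | COc1ccc(C(O)[C@H]2[C@H](O[C@@H]3C[C@H](C)CC[C@H]3C(C)C)OC(=O)[C@]2(O)Cc2cc(OC)c(O)c(OC)c2)cc1OC | intermediate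
19 | (3S,4R,5R)-4-(3,4-dimethoxybenzyl)-3-hydroxy-3-(4-hydroxy-3,5-dimethoxybenzyl)-5-[(1R,2S,5R)-menthyloxy]dihydrofuran-2(3H)-one | COc1ccc(C[C@H]2[C@H](O[C@@H]3C[C@H](C)CC[C@H]3C(C)C)OC(=O)[C@]2(O)Cc2cc(OC)c(O)c(OC)c2)cc1OC | intermediate
20 | dipotassium (2S,3R)-3-(3,4-dimethoxybenzyl)-2-hydroxy-2-(3,5-dimethoxy-4-oxidobenzyl)-4-oxobutanoate (formed in the flask) | [K+].[K+].[O-]C(=O)[C@](O)(Cc1cc(OC)c([O-])c(OC)c1)[C@H](C=O)Cc1ccc(OC)c(OC)c1 | intermediate
21 | dipotassium (2S,3S)-3-(3,4-dimethoxybenzyl)-2,4-dihydroxy-2-(3,5-dimethoxy-4-oxidobenzyl)butanoate (formed in the flask) | [K+].[K+].[O-]C(=O)[C@](O)(Cc1cc(OC)c([O-])c(OC)c1)[C@H](CO)Cc1ccc(OC)c(OC)c1 | intermediate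
22 | (3S,4S)-4-(3,4-dimethoxybenzyl)-3-hydroxy-3-(4-hydroxy-3,5-dimethoxybenzyl)dihydrofuran-2(3H)-one | COc1ccc(C[C@H]2COC(=O)[C@]2(O)Cc2cc(OC)c(O)c(OC)c2)cc1OC | target

**Step count**

Total: 11 steps. Longest linear sequence: 8 steps (1, 2, 3, 5, 8, 9, 10, 11, from syringaldehyde).

**Steps most likely to fail, with fallbacks**

Step 8. The dipole may add with the reverse regiochemistry (oxygen to C4), or dimerize faster than it adds to the hindered trisubstituted alkene. Fallback, setting out from 5, 10 and 4 and coming back to the route at 16: veratraldehyde 10 is condensed with propane-1,3-dithiol (BF3·OEt2, CH2Cl2) to 2-(3,4-dimethoxyphenyl)-1,3-dithiane F1. Its 2-lithio derivative (n-BuLi, THF, −78 °C) should add 1,4 to butenolide 5 on the face anti to the menthyloxy group, forming the same benzylic C–C4 bond, and give after protonation the 4,5-trans lactone F2. Enolate hydroxylation (KHMDS, 3-phenyl-2-(phenylsulfonyl)oxaziridine, THF, −78 °C) should give the 3-hydroxy lactone F3. Its dianion (LDA, 2.2 equiv, THF/DMPU, −78 to −20 °C) should be benzylated by chloride 4 (NaI added) anti to the C4 substituent, which leaves the hydroxyl cis to it, to give the tertiary alcohol F4. Hydrolysis of the dithiane (I2, NaHCO3, aqueous acetone, 0 °C) unveils the aryl ketone and gives 16.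

Step 11. The ring-opened β-hydroxy aldehyde may epimerize at C4 or undergo retro-aldol cleavage in hydroxide before hydride reduction. Fallback, setting out from 19 and coming back at 22: the acetal is cleaved under acid instead (2 M HCl, dioxane, 50 °C) to the lactol 5-hydroxy lactone F7, a mixture of anomers. Its aldehyde–acid tautomer is reduced without added base (NaBH4, THF/pH 7 phosphate buffer, 0 °C), and acidification closes the lactone to 22, so the aldehyde never meets hydroxide.

Step 10. Hydrogenolysis of the hindered aryl ketone may stall at the carbinol, or, if forced with stronger acid, lose configuration at C4 through dehydration to a styrene and unselective re-hydrogenation. Fallback, setting out from 16 and coming back at 19: the ketone is condensed with tosylhydrazide (EtOH, cat. AcOH, 60 °C) to the tosylhydrazone F5. Reduction with catecholborane (CHCl3, 0 °C) and then NaOAc·3H2O at reflux should give, through a diazene that loses N2 without any benzylic cation, the methylene compound F6, the O-benzyl ether of 19. Neutral hydrogenolysis (H2 1 atm, Pd/C, EtOAc, rt) removes the benzyl ether and gives 19.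

**Further compounds**

F1 | step 8 | 2-(3,4-dimethoxyphenyl)-1,3-dithiane | COc1ccc(C2SCCCS2)cc1OC
F2 | step 8 | (4R,5R)-4-[2-(3,4-dimethoxyphenyl)-1,3-dithian-2-yl]-5-[(1R,2S,5R)-menthyloxy]dihydrofuran-2(3H)-one (4,5-trans) | COc1ccc(C2(SCCCS2)[C@H]4[C@H](O[C@@H]3C[C@H](C)CC[C@H]3C(C)C)OC(=O)C4)cc1OC
F3 | step 8 | 3-hydroxy derivative of F2 with the hydroxyl trans to the C4 substituent | COc1ccc(C2(SCCCS2)[C@H]4[C@H](O[C@@H]3C[C@H](C)CC[C@H]3C(C)C)OC(=O)[C@@H]4O)cc1OC
F4 | step 8 | 3-[4-(benzyloxy)-3,5-dimethoxybenzyl]-4-[2-(3,4-dimethoxyphenyl)-1,3-dithian-2-yl]-3-hydroxy-5-[(1R,2S,5R)-menthyloxy]dihydrofuran-2(3H)-one, hydroxyl cis and benzyl trans to the C4 substituent | COc1ccc(C2(SCCCS2)[C@H]4[C@H](O[C@@H]3C[C@H](C)CC[C@H]3C(C)C)OC(=O)[C@]4(O)Cc2cc(OC)c(OCc3ccccc3)c(OC)c2)cc1OC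
F5 | step 10 | tosylhydrazone of ketone 16 | COc1ccc(C(=NNS(=O)(=O)c2ccc(C)cc2)[C@H]2[C@H](O[C@@H]3C[C@H](C)CC[C@H]3C(C)C)OC(=O)[C@]2(O)Cc2cc(OC)c(OCc3ccccc3)c(OC)c2)cc1OC
F6 | step 10 | (3S,4R,5R)-3-[4-(benzyloxy)-3,5-dimethoxybenzyl]-4-(3,4-dimethoxybenzyl)-3-hydroxy-5-[(1R,2S,5R)-menthyloxy]dihydrofuran-2(3H)-one | COc1ccc(C[C@H]2[C@H](O[C@@H]3C[C@H](C)CC[C@H]3C(C)C)OC(=O)[C@]2(O)Cc2cc(OC)c(OCc3ccccc3)c(OC)c2)cc1OC
F7 | step 11 | (3S,4R)-4-(3,4-dimethoxybenzyl)-3,5-dihydroxy-3-(4-hydroxy-3,5-dimethoxybenzyl)dihydrofuran-2(3H)-one (lactol, both anomers) | COc1ccc(C[C@H]2C(O)OC(=O)[C@]2(O)Cc2cc(OC)c(O)c(OC)c2)cc1OC
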